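Reagent is conserved: each unit charged is free in one of the two phases, or has consumed one starting material, or sits as the second unit in over-reacted product. Count everything as a fraction of the starting material charged.

all flasks: starting material 14 mM
- dawn: reagent in the second phase 7.8 mM; protic impurity 1.4 mM; run made earlier
- midnight: reagent in the second phase 11 mM; protic impurity 1.4 mM; run made earlier
- ash: reagent in the second phase 4.00 mM; protic impurity 1.40 mM; time 5.0 h; volume of the second phase over the first 1.0
- larch: reagent in the second phase 14.0 mM; protic impurity 1.40 mM; time 5.0 h; volume of the second phase over the first 1.0

| run | time / h | target / % |
|---|---|---|
| dawn | 0.417 | 3 |
| dawn | 0.833 | 5 |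
| dawn | 1.33 | 12 |
| dawn | 2.50 | 17 |
| dawn | 5.00 | 22 |
| midnight | 0.417 | 6 |
| midnight | 1.33 | 15 |
| midnight | 2.50 | 19 |
| midnight | 4.00 | 24 |
| midnight | 5.00 | 23 |

(scatter of a reading: 2 percentage points)

- in the second phase: reagent in the second phase; everything else is in the first
- charges count per volume of the first phase; a concentration in a rate is the amount of a species over the volume of its own phase; every rate counts per litre of the first phase
- the numbers in the tables scatter with a standard deviation of 2 percentage points
- candidate steps: reagent in the reaction phase <-> reagent in the second phase; starting material + reagent in the reaction phase -> target; reagent in the reaction phase + target -> over-reacted product; starting material + protic impurity -> quenched substrate; target <-> isomer of the product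
- the earlier runs hold the two phases in the same ratio of volumes as the flask asked about

1. the winner by amount of target, in percent of the starting material charged; "neither" if no more than 2 percentage points parts them (ash / larch / neither)
2. how much target is there at the end, in percent of the starting material charged: ash
3. how much target is there at the end, in percent of the starting material charged: larch

My own reckoning starts from the impurity. I let it take its own charge of starting material, which leaves m = 90.0% for the reagent. Now divide the rate of target by the rate of starting-material loss. This reckoning sets aside the step from target to isomer of the product, whose rate holds no reagent; for the two reagent steps, reagent concentration and time drop out: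

d(target)/d(starting material) = −1 + s·target/starting material

Here s is the selectivity factor. Taking s = 2 puts the peak at m/4 = 22.5%, close to the last readings of 24% and 23% in midnight; dawn still climbs from 17% to 22%, so it shows no peak. With x as the share of m left:

target = m·x·(1 − x)
reagent spent = m·(1 − x)·(2 − x)

The two extremes are solved by the budget, reagent charged over starting material charged. Ash has 28.6%. With that budget spent, x = 0.747 and target is 17.0%. Larch has 100%. With that budget spent, x = 0.333 and target is 20.0%, more than the ash ceiling.

The peak itself sits at x = 0.5, so the reagent spent at the peak is 67.5%. Midnight reads level from 4.00 h, and larch is richer in reagent, so I put larch between 20.0% and 22.5%, and ash somewhere under its ceiling.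

The forecast gave 13% for ash, 23% for larch and larch as winner, noting of ash: “It cannot exceed about 17% even if all the reagent is consumed.”

The flask gives 13.0% for ash and 27.6% for larch, so larch wins.

    reagent in the reaction phase ⇌ reagent in the second phase, rate k1*([reagent in the reaction phase] - [reagent in the second phase]/K1) per volume of the first phase (partition coefficient = 0.370, kL = 1.04 /h)
    starting material + reagent in the reaction phase → target (k = 29.5 /M/h)
    reagent in the reaction phase + target → over-reacted product (k = 26.6 /M/h)
    starting material + protic impurity → quenched substrate (k = 954 /M/h)
    target ⇌ isomer of the product (K = 0.373, k = 0.219 /h)

Against the 67.5% spent at my peak, larch has spent 65.4% at 5.00 h, with target above my 22.5%. Ash has spent 20.0%, and the same flask read at 80 min has spent 7.02%, holding 5.92% target. At 5.00 h, ash makes target 2.01 times as fast as it uses it up. Left until 50.0 h, ash holds 16.5%.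

Readings and results are simulated from invented constants, and the scatter is random.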